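## Structural features

The target, 1-[(2R,5R)-5-butyloxolan-2-yl]hexadecan-2-one, is a C24 molecule made of one saturated five-membered ether ring (O1, C2–C5) and two unbranched chains. C5 carries an n-butyl group; C2 carries a methylene (C1') leading to a ketone carbonyl (C2') that bears a linear tetradecyl group. The only stereocentres are C2 and C5, which face each other across the ring oxygen. With the ranks O1 > C1' > C3 at C2 and O1 > C4 > butyl at C5, the descriptors (2R,5R) put both ring hydrogens on one face, so the substituents are cis. The carbonyl is β to O1, so base or strong acid can open the ring by β-elimination to an enone and let it reclose without control; C2 is therefore configurationally fragile once the ketone exists, while the rest is inert hydrocarbon. The difficulty is stereochemical, not constitutional: both ring substituents start with a plain CH2, no nearby functional group can relay absolute configuration, and cis- and trans-2,5-dialkyloxolanes are too close in energy for equilibration to help. The key step uses the fact that the O1/C2–C5 ring with its two α-substituents is the perhydro form of a 2,5-dialkylfuran, so that four hydrogens delivered to one face of the flat heteroarene create C2 and C5 together and cis. The ketone carbon passes through that step as a silyl-protected (S)-carbinol, an internal stereochemical reference that is erased in the last step.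

## Logic of the disconnections

10 ⇒ 9. No skeletal bond is cut; the C2'=O bond is traced back to a C2'–H and an O–H bond. The β-alkoxy ketone is the one fragile element of 10, and as a carbinol it cannot expel O1. The carbinol carbon is also a third stereocentre, which turns the two possible cis ring antipodes into diastereomers, so 9 can be purified to a single stereoisomer. The forward step must oxidise a secondary alcohol without base strong enough to start β-elimination and without strong acid, so that C2 survives.

9 ⇒ 8. The O–H bond is replaced by an O–Si bond. A free secondary hydroxyl is a liability in the hydrogenation that precedes it, whereas the silyl ether is inert there. Nothing is gained in size, but the reduction becomes cleaner. The forward step must remove silicon without touching the ring, and it is the point at which a minor diastereomer is separated.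

8 ⇒ 6. The four bonds C2–H, C3–H, C4–H and C5–H are cut; no ring is opened and no carbon–carbon bond is touched. This removes both ring stereocentres at once and leads to a flat furan that already holds the whole carbon skeleton. The forward step must add two equivalents of hydrogen to the same face, choose that face in the absolute sense, leave the C–O bonds of ring and silyl ether intact, and not disturb the carbinol centre; the half-reduced enol ether 7 is passed through without isolation. The silyl group of 6 answers the last two demands. A free hydroxyl beside a basic ruthenium hydride could be dehydrogenated and re-hydrogenated, which would blur the reference centre. The bulky silyloxy group is inert and also makes the two furan arms clearly unequal in size.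

6 ⇒ 5. The O–Si bond is cut. This is a routine protection whose only demand is that the acid-sensitive furan sees neutral or mildly basic conditions.

5 ⇒ 2 + 4. The bond between furan C2 and C1' is cut. It is the only carbon–carbon bond the route forms, and it divides the C24 skeleton into a C8 heteroaryl nucleophile and a C16 electrophile whose oxygen becomes the carbinol oxygen. 4 comes from 3 by removal of its single α-hydrogen. The forward step needs metalation at the only free α-position of 3 and attack at the terminal carbon of 2, leaving the stereocentre of 2 untouched.

2 ⇒ 1. No bond of 2 is cut; one enantiomer is taken from the racemate. The racemic epoxide is a cheap bulk chemical, so a resolution that sacrifices the other half is acceptable. The forward step must discriminate the enantiomers almost completely, because the enantiopurity of the reference centre is what later makes facial errors visible and separable.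

## Other disconnections considered

Alternative 1: The cut is made at C2–C1' and at the bond between C5 and the first butyl carbon. This traces the oxolane back to furan A1 and the three carbons spanning the two cuts to 1,1,3,3-tetrabromopropan-2-one A2.
- Forward key step: Zn–Cu couple would reduce A2 to an oxyallyl cation that adds across the 2- and 5-positions of A1 in a (4+3) cycloaddition. The same reductant removes the two remaining bromines, giving the bicyclic enone A3 (meso-8-oxabicyclo[3.2.1]oct-6-en-3-one).
- In its favour: both new C–C bonds are tied into a bridged ring and can only lie on the same face. On the cis relationship this plan is better than the chosen one, where cis rests on kinetic same-face delivery of hydrogen. The materials are bulk chemicals, which is equal to the chosen plan.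
- Against it here: A3 is achiral, so the absolute configuration must come from a later desymmetrisation, for instance enantioselective enolisation of the hydrogenated ketone with a chiral lithium amide such as C2-symmetric LiN[CH(CH3)Ph]2 (the enantiomer that leads to 10) and oxidative cleavage of the silyl enol ether. The carbonyl bridge must be broken, and the arms that result are only one and two carbons long. The butyl group would need three more carbons attached to an epimerisable α-alkoxy aldehyde, and the ketone arm would need a tetradecyl group by acyl substitution.
- Comparison: structurally, A3 holds 7 of the 24 carbons, whereas the chosen precursor holds all 24. Mechanistically, ring strain fixes the relative configuration more surely than facial selection on a flat ring, but a stoichiometric chiral base is no surer a source of absolute configuration than a chiral hydrogenation catalyst. In step economy about ten operations stand against six.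

Alternative 2: The cut is the C3–C4 bond, read as an alkene, preceded by one ring C–O bond. The oxolane becomes the acyclic bis-allylic ether A4 (({[(3S)-3-{[(3R)-hept-1-en-3-yl]oxy}pent-4-en-1-yl]oxy}methyl)benzene).
- Forward key step: second-generation Grubbs catalyst would join the two vinyl groups of A4 by ring-closing metathesis with loss of ethylene, giving the dihydrofuran A5 ((2S,5R)-2-[2-(benzyloxy)ethyl]-5-butyl-2,5-dihydrofuran). A4 would come from an enantioenriched allylic alcohol and a linear allylic carbonate by branched-selective allylic etherification with [Ir(cod)Cl]2 and a chiral phosphoramidite.
- In its favour: C2 and C5 are made one at a time as allylic C–O centres under reagent control and are not touched by the metathesis. Relative and absolute configuration are settled and can be checked before the ring exists, which is better than the chosen plan on stereochemical security. Five-membered ring-closing metathesis of a 1,6-diene is at least the equal of the hydrogenation in dependability.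
- Against it here: the diastereoselectivity of the etherification with a secondary alkoxide depends on matching catalyst and substrate. A5 carries only a two-carbon arm. After hydrogenation of the alkene with hydrogenolysis of the benzyl ether, it still needs oxidation to a β-alkoxy aldehyde (itself prone to β-elimination), addition of a tetradecyl Grignard reagent and a second oxidation.
- Comparison: the last step is the same carbinol-to-ketone oxidation as in the chosen plan, so the fragility of the final product is equal. Structurally, the alternative builds the ring from an acyclic ether and adds the C14 chain late; the chosen plan has ring and chain from its first C–C bond. Mechanistically, it replaces one stereo-defining step of uncertain facial selectivity by two well-understood ones. In step economy about nine to ten steps with two chiral inputs stand against six with one resolution.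

Alternative 3: The cut is the C2–C3 bond. The ring opens to the iodide A6 (ethyl (2E)-3-{[(3R)-1-iodoheptan-3-yl]oxy}prop-2-enoate), in which C5 is a secondary ether carbon and C2 is the β-carbon of an alkoxyacrylate.
- Forward key step: Bu3SnH with AIBN would turn the C–I bond into a primary radical at C3 that adds to the acrylate β-carbon in a 5-exo-trig closure, giving the ester A7 (ethyl 2-[(2R,5R)-5-butyloxolan-2-yl]acetate).
- In its favour: this type of closure is known for high cis-2,5 selectivity, explained by a chair-like transition state with the butyl group pseudo-equatorial and the (E)-acrylate extended, so C2 is set by C5 alone. C5 is an ordinary secondary carbinol available in high enantiomeric purity, which makes the absolute configuration more predictable than in the chosen plan (better). A7 has its ester carbon at the ketone oxidation level, so the target follows by a Weinreb amide and a tetradecyl Grignard reagent. That end game equals the chosen plan in step count and needs no oxidant.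
- Against it here: a stoichiometric tin hydride leaves lipophilic residues that are hard to remove from an equally lipophilic product. About four steps lead to A6 (an enantioenriched 1,3-diol derivative, conjugate addition of the carbinol to a propiolate ester, iodide formation). The β-alkoxy ester and amide must survive basic organometallic reagents, the same β-elimination hazard that the chosen plan meets only in its last step.
- Comparison: structurally, A7 holds 10 of the 24 skeletal carbons and the C14 chain comes last. Mechanistically, substrate-controlled radical addition is better precedented for purely dialkyl patterns than catalyst-controlled hydrogenation. In step economy about seven to eight steps stand against six.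

Key step: step 4

Assumption (configuration bookkeeping): opening of the (S)-epoxide at its terminal carbon keeps the descriptor S, because the former oxirane CH2 still outranks the alkyl chain; (2R,5R) is the cis isomer in 8, 9 and 10, so the structures are mutually consistent and need no correction.

Assumption (ligand antipode): the (R,R)-antipode of the carbene precursor SINpEt·HBF4 (1,3-bis[(1R)-1-(naphthalen-1-yl)ethyl]-4,5-dihydroimidazolium tetrafluoroborate) is written; if the sense of induction on this substrate is the opposite, the (S,S)-antipode is used and nothing else changes.

Assumption (order of reduction): the first equivalent of hydrogen is taken to add across the less hindered C4–C5 bond on the butyl side, giving 7; the reverse order would lead to the same product 8.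

## Route

Step 1
Reactants: 1 racemic 2-tetradecyloxirane (1,2-epoxyhexadecane)
Product: 2 (2S)-2-tetradecyloxirane
Conditions: (S,S)-(salen)Co(OAc) (0.5 mol%), H2O (0.55 equiv), THF, 0 °C → rt
Reagents that add atoms: none
Why: Hydrolytic kinetic resolution: the chiral acetate complex of trivalent cobalt (salen = N,N'-bis(3,5-di-tert-butylsalicylidene)cyclohexane-1,2-diamine dianion) activates epoxide and water together, and with the (S,S)-ligand it should hydrolyse the (R)-epoxide at its terminal carbon much faster, as is usual for alkyl-substituted terminal epoxides. No stereocentre is created, one is selected; with slightly more than half an equivalent of water the (S)-epoxide should remain in high enantiomeric purity and is freed from the polar, crystalline diol by filtration from hexane and a silica plug.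

Step 2
Reactants: 2 (2S)-2-tetradecyloxirane; 3 2-butylfuran
Product: 5 (2S)-1-(5-butylfuran-2-yl)hexadecan-2-ol, via (5-butylfuran-2-yl)lithium 4 (not isolated)
Conditions: 3, n-BuLi, THF, 0 °C → rt; then 2, THF, 0 °C → rt; aq NH4Cl
Reagents that add atoms: none
Why: α-Metalation of the furan at its only free α-position, then SN2 opening of the monosubstituted epoxide at the unhindered terminal carbon. The carbinol carbon is not a reaction site, so its configuration is carried over unchanged; excess volatile 3 is removed under vacuum.

Step 3
Reactants: 5 (2S)-1-(5-butylfuran-2-yl)hexadecan-2-ol
Product: 6 tert-butyl{[(2S)-1-(5-butylfuran-2-yl)hexadecan-2-yl]oxy}dimethylsilane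
Conditions: TBSCl, imidazole, DMF, rt
Reagents that add atoms: tert-butyldimethylsilyl chloride (TBSCl), CC(C)(C)[Si](C)(C)Cl
Why: Imidazole-promoted O-silylation of a secondary alcohol, under conditions mild enough for the furan. The silyl ether cannot form a ruthenium alkoxide or be dehydrogenated in step 4, and it makes the C2 arm far bulkier than the butyl arm.

Step 4
Reactants: 6 tert-butyl{[(2S)-1-(5-butylfuran-2-yl)hexadecan-2-yl]oxy}dimethylsilane
Product: 8 tert-butyl({(2S)-1-[(2R,5R)-5-butyloxolan-2-yl]hexadecan-2-yl}oxy)dimethylsilane, via (5R)-4,5-dihydrofuran silyl ether 7 (not isolated)
Conditions: Ru(cod)(2-methylallyl)2 (5 mol%), (R,R)-SINpEt·HBF4 (10 mol%), KOtBu (15 mol%), hexane, 70 °C; then 6, H2 (100 bar), hexane, 25 °C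
Reagents that add atoms: none
Why: This is the dearomatising hydrogenation of a 2,5-disubstituted furan by a chiral ruthenium N-heterocyclic carbene catalyst, the enantioselective counterpart of the all-cis furan reductions over Rh/Al2O3. The carbene complex formed from the ruthenium precursor, the imidazolinium salt and KOtBu becomes a ruthenium hydride under H2, binds one π face of the furan and delivers two hydrogens to that face of one C=C bond by insertion into Ru–H and hydrogenolysis of the Ru–C bond. The enol ether 7 that results has lost the aromatic stabilisation and is reduced again without leaving the reaction mixture. No ring is closed and no skeletal bond is formed; only the C2–H, C3–H, C4–H and C5–H bonds are made. C5 is set under catalyst control, the chiral carbene ligand deciding which face of the heteroarene meets the metal hydride. C2 follows from C5: the catalyst adds to the face of 7 opposite to the butyl group now projecting from C5, which is the face that already received hydrogen, so the hydrogens at C2 and C5 end up cis, and the ligand reinforces this. The step needs enantiofacial selectivity on a ring whose two substituents both begin with CH2, and chemoselectivity against C–O hydrogenolysis; the branched silyloxy arm beside a slim butyl arm gives the ligand a steric difference to read, and the mild temperature and hydrocarbon medium spare the ring and silyl C–O bonds. Whatever facial error remains is converted by the untouched (S)-centre into a diastereomer that is removed after step 5.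

Step 5
Reactants: 8 tert-butyl({(2S)-1-[(2R,5R)-5-butyloxolan-2-yl]hexadecan-2-yl}oxy)dimethylsilane
Product: 9 (2S)-1-[(2R,5R)-5-butyloxolan-2-yl]hexadecan-2-ol
Conditions: TBAF, THF, 0 °C → rt; chromatography on silica
Reagents that add atoms: none
Why: Fluoride-induced desilylation driven by the strong Si–F bond; the oxolane and all three stereocentres are inert to fluoride. Here 9 and any ring-antipodal diastereomer from step 4 differ as syn and anti β-hydroxy ethers and should separate on silica.

Step 6
Reactants: 9 (2S)-1-[(2R,5R)-5-butyloxolan-2-yl]hexadecan-2-ol
Product: 10 1-[(2R,5R)-5-butyloxolan-2-yl]hexadecan-2-one
Conditions: Dess–Martin periodinane, pyridine, CH2Cl2, 0 °C → rt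
Reagents that add atoms: none
Why: Dess–Martin oxidation: the carbinol exchanges onto the periodinane and acetate removes the α-hydrogen, giving the ketone under near-neutral conditions with pyridine taking up the acetic acid. This oxidant is used in place of an activated-DMSO oxidation because it needs no amine base that could trigger β-elimination of the ring oxygen, so C2 should keep its configuration; the (S)-carbinol centre is erased as intended.

## Compound list

1 | racemic 2-tetradecyloxirane (1,2-epoxyhexadecane) | CCCCCCCCCCCCCCC1CO1 | starting material
2 | (2S)-2-tetradecyloxirane | CCCCCCCCCCCCCC[C@H]1CO1 | intermediate
3 | 2-butylfuran | CCCCc1ccco1 | starting material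
4 | (5-butylfuran-2-yl)lithium | [Li]c1ccc(CCCC)o1 | intermediate, not isolated
5 | (2S)-1-(5-butylfuran-2-yl)hexadecan-2-ol | CCCCCCCCCCCCCC[C@H](O)Cc1ccc(CCCC)o1 | intermediate
6 | tert-butyl{[(2S)-1-(5-butylfuran-2-yl)hexadecan-2-yl]oxy}dimethylsilane | CCCCCCCCCCCCCC[C@H](O[Si](C)(C)C(C)(C)C)Cc1ccc(CCCC)o1 | intermediate
7 | tert-butyl({(2S)-1-[(5R)-5-butyl-4,5-dihydrofuran-2-yl]hexadecan-2-yl}oxy)dimethylsilane | CCCCCCCCCCCCCC[C@H](O[Si](C)(C)C(C)(C)C)CC1=CC[C@@H](CCCC)O1 | intermediate, not isolated
8 | tert-butyl({(2S)-1-[(2R,5R)-5-butyloxolan-2-yl]hexadecan-2-yl}oxy)dimethylsilane | CCCCCCCCCCCCCC[C@H](O[Si](C)(C)C(C)(C)C)C[C@H]1CC[C@@H](CCCC)O1 | intermediate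
9 | (2S)-1-[(2R,5R)-5-butyloxolan-2-yl]hexadecan-2-ol | CCCCCCCCCCCCCC[C@H](O)C[C@H]1CC[C@@H](CCCC)O1 | intermediate
10 | 1-[(2R,5R)-5-butyloxolan-2-yl]hexadecan-2-one | CCCCCCCCCCCCCCC(=O)C[C@H]1CC[C@@H](CCCC)O1 | target

## Step count and least certain steps

Total step count: 6. Longest linear sequence: 6 steps (1 → 2 → 5 → 6 → 8 → 9 → 10); 3 enters in step 2.

Step 4 (key step). The most likely failure is weak enantiofacial discrimination, because the ligand must tell apart two arms that both start with CH2. Slow turnover or arrest at the enol ether stage is also possible, because the silyloxy arm crowds one α-position. Changing the ligand antipode or the pressure is only an adjustment. The fallback gives up catalyst control and lets the reference centre do the work. It sets out from 5: hydrogenation of the unprotected furyl carbinol over 5% Rh/Al2O3 under H2 in ethyl acetate at room temperature should add hydrogen all-cis with no facial preference. The product would be a mixture of 9 and its ring-antipodal diastereomer (2S)-1-[(2S,5S)-5-butyloxolan-2-yl]hexadecan-2-ol F1, to be separated by chromatography. The route is rejoined at 9 and steps 3 to 5 are skipped. The price is that at most half of the material is used and that everything depends on the separation.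

Step 2. The most likely failure is slow opening of an unactivated long-chain epoxide by a furyllithium that is only moderately nucleophilic but quite basic. That allows incomplete conversion or competing deprotonation of the epoxide. Adding BF3·OEt2 would be a change of conditions only. The fallback changes which partner carries the epoxide and brings the long chain in by a different C–C bond formation. It sets out from 4, which is treated with BF3·OEt2 and commercial (R)-epichlorohydrin at −78 °C to give (2R)-1-(5-butylfuran-2-yl)-3-chloropropan-2-ol F2. NaOH closes this to 2-butyl-5-{[(2R)-oxiran-2-yl]methyl}furan F3. Tridecylmagnesium bromide with catalytic CuI then opens F3 at its terminal carbon, and the route is rejoined at 5. The stereocentre is never a reaction site; its descriptor changes from R to S in the last operation only because the ranks of its two carbon substituents are exchanged. This fallback also makes the resolution of step 1 unnecessary.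

Step 1. The most likely failure is a resolution that stops early, because the waxy, water-immiscible C16 epoxide mixes poorly with water. The recovered epoxide would then fall short of enantiopurity, with no crystallisation available to upgrade it. The fallback harvests the diol instead of the epoxide. It sets out from 1, which is resolved in the opposite sense with (R,R)-(salen)Co(OAc) and a deficiency of water (about 0.45 equiv) to give (2S)-hexadecane-1,2-diol F4, a crystalline solid whose enantiomeric purity can be raised by recrystallisation. Selective sulfonylation of the primary hydroxyl (TsCl, Bu2SnO cat., Et3N, CH2Cl2) would give (2S)-2-hydroxyhexadecyl 4-methylbenzenesulfonate F5. K2CO3 in MeOH closes the ring with the carbinol C–O bond untouched, and the route is rejoined at 2.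

## Further compounds

F1 | step 4 | (2S)-1-[(2S,5S)-5-butyloxolan-2-yl]hexadecan-2-ol | CCCCCCCCCCCCCC[C@H](O)C[C@@H]1CC[C@H](CCCC)O1
F2 | step 2 | (2R)-1-(5-butylfuran-2-yl)-3-chloropropan-2-ol | ClC[C@H](O)Cc1ccc(CCCC)o1
F3 | step 2 | 2-butyl-5-{[(2R)-oxiran-2-yl]methyl}furan | CCCCc1ccc(C[C@@H]2CO2)o1
F4 | step 1 | (2S)-hexadecane-1,2-diol | CCCCCCCCCCCCCC[C@H](O)CO
F5 | step 1 | (2S)-2-hydroxyhexadecyl 4-methylbenzenesulfonate | CCCCCCCCCCCCCC[C@H](O)COS(=O)(=O)c1ccc(C)cc1
A1 | alternative 1 | furan | c1ccoc1
A2 | alternative 1 | 1,1,3,3-tetrabromopropan-2-one | O=C(C(Br)Br)C(Br)Br
A3 | alternative 1 | meso-8-oxabicyclo[3.2.1]oct-6-en-3-one | O=C1C[C@H]2C=C[C@@H](C1)O2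
A4 | alternative 2 | ({[(3S)-3-{[(3R)-hept-1-en-3-yl]oxy}pent-4-en-1-yl]oxy}methyl)benzene | c1ccccc1COCC[C@@H](C=C)O[C@@H](C=C)CCCC
A5 | alternative 2 | (2S,5R)-2-[2-(benzyloxy)ethyl]-5-butyl-2,5-dihydrofuran | c1ccccc1COCC[C@H]1C=C[C@@H](CCCC)O1
A6 | alternative 3 | ethyl (2E)-3-{[(3R)-1-iodoheptan-3-yl]oxy}prop-2-enoate | CCCC[C@H](CCI)O/C=C/C(=O)OCC
A7 | alternative 3 | ethyl 2-[(2R,5R)-5-butyloxolan-2-yl]acetate | CCOC(=O)C[C@H]1CC[C@@H](CCCC)O1
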